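**Retrosynthetic overview**
1. The γ-hydroxy acid is unmasked last by opening an (S)-3-butylphthalide with hydroxide; the lactone serves as internal protection of the carbinol and the acid.
2. The three phenols come from global O-demethylation; the diaryl ether comes from SNAr of a ring A phenoxide on a ring B 7-fluorophthalide.
3. The fluorophthalide comes from an o-bromo benzylic alcohol (Br/Li exchange, CO2, lactonisation), made by para-selective bromination of an (S)-carbinol set by catalytic asymmetric butylzinc addition to 3-fluoro-5-methoxybenzaldehyde.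
4. The ring A phenol comes from olivetol dimethyl ether by Vilsmeier formylation and Baeyer–Villiger oxidation.
5. Both benzene rings are bought; the only ring formed is the lactone (step 5), reopened in step 8.

Assumption: 1,3-dimethoxy-5-pentylbenzene, 3-fluoro-5-methoxybenzaldehyde, di-n-butylzinc and (2S)-(−)-3-exo-(dimethylamino)isoborneol are taken as commercially available; the target stereocentre is (S).

**Route**

Step 1
Reactants: 1 1,3-dimethoxy-5-pentylbenzene (olivetol dimethyl ether)
Product: 3 2,4-dimethoxy-6-pentylbenzaldehyde, via aryliminium chloride 2 (not isolated)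
Conditions: POCl3 (1.3 equiv), DMF, 0 → 70 °C; then ice-water
Reagents that add atoms: N,N-dimethylformamide CN(C)C=O; water O; phosphoryl chloride O=P(Cl)(Cl)Cl (chloride of 2)
Why: Vilsmeier–Haack formylation attacks para to one methoxy group and ortho to the other (next to the pentyl chain), as is usual for 5-alkylresorcinol dimethyl ethers, and the iminium hydrolyses on quench.

Step 2
Reactants: 3 2,4-dimethoxy-6-pentylbenzaldehyde
Product: 5 2,4-dimethoxy-6-pentylphenol, via aryl formate 4 (not isolated)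
Conditions: mCPBA, CH2Cl2, 0 °C → rt; aq NaHCO3 wash; then K2CO3 (cat.), MeOH, rt
Reagents that add atoms: 3-chloroperoxybenzoic acid O=C(OO)c1cccc(Cl)c1
Why: Baeyer–Villiger (Dakin-type) oxidation, in which the electron-rich aryl group migrates to oxygen and the formate is then cleaved by methanolysis.

Step 3
Reactants: 6 3-fluoro-5-methoxybenzaldehyde
Product: 8 (1S)-1-(3-fluoro-5-methoxyphenyl)pentan-1-ol, via butylzinc alkoxide 7 (not isolated)
Conditions: n-Bu2Zn (1.5 equiv), (2S)-(−)-3-exo-(dimethylamino)isoborneol (5 mol%), toluene, 0 °C; then 1 M HCl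
Reagents that add atoms: di-n-butylzinc CCCC[Zn]CCCC
Why: Noyori amino-alcohol-catalysed enantioselective dialkylzinc addition, in which the (2S)-ligand–zinc complex delivers butyl to the Si face of the aryl aldehyde and so sets the only stereocentre as (S).

Step 4
Reactants: 8 (1S)-1-(3-fluoro-5-methoxyphenyl)pentan-1-ol
Product: 9 (1S)-1-(2-bromo-3-fluoro-5-methoxyphenyl)pentan-1-ol
Conditions: NBS (1.05 equiv), MeCN, 0 °C → rt, dark
Reagents that add atoms: N-bromosuccinimide O=C1CCC(=O)N1Br
Why: Electrophilic aromatic bromination goes para to the methoxy group, between the carbinol and the small fluorine (the same sense as the 2-bromination of 3,5-dimethoxybenzyl alcohols), and leaves the stereocentre untouched.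

Step 5
Reactants: 9 (1S)-1-(2-bromo-3-fluoro-5-methoxyphenyl)pentan-1-ol
Product: 12 (3S)-3-butyl-7-fluoro-5-methoxy-2-benzofuran-1(3H)-one, via dilithio species 10 (not isolated), via hydroxy acid 11 (not isolated)
Conditions: n-BuLi (2.2 equiv), THF, −78 °C; CO2 (g), −78 °C → rt; then 2 M HCl, rt
Reagents that add atoms: carbon dioxide O=C=O; n-butyllithium [Li]CCCC (lithium of 10)
Why: Bromine–lithium exchange on the lithium alkoxide (kept at −78 °C so the o-fluoroaryllithium does not lose LiF), carboxylation and acid-promoted lactonisation close the phthalide through the carbinol oxygen, so the C–O stereocentre stays (S).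

Step 6
Reactants: 12 (3S)-3-butyl-7-fluoro-5-methoxy-2-benzofuran-1(3H)-one; 5 2,4-dimethoxy-6-pentylphenol
Product: 13 (3S)-3-butyl-7-(2,4-dimethoxy-6-pentylphenoxy)-5-methoxy-2-benzofuran-1(3H)-one
Conditions: Cs2CO3 (1.5 equiv), DMSO (degassed), 100 °C, argon
Reagents that add atoms: none
Why: Nucleophilic aromatic substitution (SNAr), in which the fluoride ortho to the coplanar lactone carbonyl is displaced by the cesium phenoxide through a Meisenheimer adduct, while the weakly acidic C-3 hydrogen is not removed by carbonate.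

Step 7
Reactants: 13 (3S)-3-butyl-7-(2,4-dimethoxy-6-pentylphenoxy)-5-methoxy-2-benzofuran-1(3H)-one
Product: 14 (3S)-3-butyl-7-(2,4-dihydroxy-6-pentylphenoxy)-5-hydroxy-2-benzofuran-1(3H)-one
Conditions: BBr3 (6 equiv), CH2Cl2, −78 °C → rt; then ice-water
Reagents that add atoms: none
Why: Lewis-acid cleavage of the three aryl methyl ethers; the diaryl ether and lactone are inert and the benzylic C–O bond does not ionise because both ring oxygens are meta to it, so (S) is kept.

Step 8
Reactants: 14 (3S)-3-butyl-7-(2,4-dihydroxy-6-pentylphenoxy)-5-hydroxy-2-benzofuran-1(3H)-one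
Product: 16 2-(2,4-dihydroxy-6-pentylphenoxy)-4-hydroxy-6-[(1S)-1-hydroxypentyl]benzoic acid, via tetrasodium salt 15 (not isolated)
Conditions: 2 M NaOH (aq, 6 equiv), THF, degassed, argon, 50 °C; then 0 °C, 1 M HCl to pH 3–4, cold EtOAc extraction, evaporation below 20 °C
Reagents that add atoms: sodium hydroxide [Na+].[OH-]
Why: Lactone saponification by acyl–oxygen cleavage keeps the carbinol configuration (S), and cold, mildly acidic protonation frees the acid before it can relactonise.

**Compound list**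
1 | 1,3-dimethoxy-5-pentylbenzene (olivetol dimethyl ether) | CCCCCc1cc(OC)cc(OC)c1 | starting material
2 | N-[(2,4-dimethoxy-6-pentylphenyl)methylidene]-N-methylmethanaminium chloride | CCCCCc1cc(OC)cc(OC)c1C=[N+](C)C.[Cl-] | intermediate
3 | 2,4-dimethoxy-6-pentylbenzaldehyde | CCCCCc1cc(OC)cc(OC)c1C=O | intermediate
4 | 2,4-dimethoxy-6-pentylphenyl formate | CCCCCc1cc(OC)cc(OC)c1OC=O | intermediate
5 | 2,4-dimethoxy-6-pentylphenol | CCCCCc1cc(OC)cc(OC)c1O | intermediate
6 | 3-fluoro-5-methoxybenzaldehyde | COc1cc(F)cc(C=O)c1 | starting material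
7 | butylzinc (1S)-1-(3-fluoro-5-methoxyphenyl)pentan-1-olate | CCCC[C@H](O[Zn]CCCC)c1cc(F)cc(OC)c1 | intermediate
8 | (1S)-1-(3-fluoro-5-methoxyphenyl)pentan-1-ol | CCCC[C@H](O)c1cc(F)cc(OC)c1 | intermediate
9 | (1S)-1-(2-bromo-3-fluoro-5-methoxyphenyl)pentan-1-ol | CCCC[C@H](O)c1cc(OC)cc(F)c1Br | intermediate
10 | lithium (1S)-1-(3-fluoro-2-lithio-5-methoxyphenyl)pentan-1-olate | CCCC[C@H](O[Li])c1cc(OC)cc(F)c1[Li] | intermediate
11 | 2-fluoro-6-[(1S)-1-hydroxypentyl]-4-methoxybenzoic acid | CCCC[C@H](O)c1cc(OC)cc(F)c1C(=O)O | intermediate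
12 | (3S)-3-butyl-7-fluoro-5-methoxy-2-benzofuran-1(3H)-one | CCCC[C@@H]1OC(=O)c2c(F)cc(OC)cc21 | intermediate
13 | (3S)-3-butyl-7-(2,4-dimethoxy-6-pentylphenoxy)-5-methoxy-2-benzofuran-1(3H)-one | CCCCCc1cc(OC)cc(OC)c1Oc1cc(OC)cc2c1C(=O)O[C@H]2CCCC | intermediate
14 | (3S)-3-butyl-7-(2,4-dihydroxy-6-pentylphenoxy)-5-hydroxy-2-benzofuran-1(3H)-one | CCCCCc1cc(O)cc(O)c1Oc1cc(O)cc2c1C(=O)O[C@H]2CCCC | intermediate
15 | tetrasodium 2-(2,4-dioxido-6-pentylphenoxy)-6-[(1S)-1-hydroxypentyl]-4-oxidobenzoate | CCCCCc1cc([O-])cc([O-])c1Oc1cc([O-])cc([C@@H](O)CCCC)c1C(=O)[O-].[Na+].[Na+].[Na+].[Na+] | intermediate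
16 | 2-(2,4-dihydroxy-6-pentylphenoxy)-4-hydroxy-6-[(1S)-1-hydroxypentyl]benzoic acid | CCCCCc1cc(O)cc(O)c1Oc1cc(O)cc([C@@H](O)CCCC)c1C(=O)O | target

**Totals and risks**
Total step count: 8. Longest linear sequence: 6 steps (6 → 16, steps 3–8).

The three steps most likely to fail, in order of risk, are step 6, step 8 and step 5.

Step 6 is the weakest point. The fluoride is activated only by a lactone carbonyl, the phenoxide is di-ortho-substituted and air-sensitive, and the temperature needed may degrade the lactone. The fallback sets out from 9 and comes back at 13, and moves the substitution to an aldehyde-activated fluoride. Alcohol 9 is protected (MOMCl, i-Pr2NEt, CH2Cl2) as (S)-2-bromo-1-fluoro-5-methoxy-3-[1-(methoxymethoxy)pentyl]benzene F1. Br/Li exchange (n-BuLi, THF, −78 °C) and DMF quench give 2-fluoro-4-methoxy-6-[(1S)-1-(methoxymethoxy)pentyl]benzaldehyde F2. SNAr with phenol 5 (K2CO3, DMF, 80 °C) gives 2-(2,4-dimethoxy-6-pentylphenoxy)-4-methoxy-6-[(1S)-1-(methoxymethoxy)pentyl]benzaldehyde F3. Pinnick oxidation (NaClO2, NaH2PO4, excess 2-methyl-2-butene, t-BuOH/H2O) gives 2-(2,4-dimethoxy-6-pentylphenoxy)-4-methoxy-6-[(1S)-1-(methoxymethoxy)pentyl]benzoic acid F4. HCl in MeOH at 50 °C removes the acetal to 2-(2,4-dimethoxy-6-pentylphenoxy)-6-[(1S)-1-hydroxypentyl]-4-methoxybenzoic acid F5, which lactonises in the same flask to 13.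

Step 8 can fail because the para-phenoxide slows lactone opening and the free γ-hydroxy acid can relactonise during acidification. The fallback sets out from 14 and comes back at 16, and frees the acid without any acid. After the same NaOH opening, the solution is brought to pH 8 with CO2 and freeze-dried to sodium 2-(2,4-dihydroxy-6-pentylphenoxy)-4-hydroxy-6-[(1S)-1-hydroxypentyl]benzoate F6. Its carboxylate is alkylated (BnBr, DMF, 0 °C) to benzyl 2-(2,4-dihydroxy-6-pentylphenoxy)-4-hydroxy-6-[(1S)-1-hydroxypentyl]benzoate F7. Neutral hydrogenolysis (H2 1 atm, Pd/C, EtOAc, rt) then gives 16.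

Step 5 can fail because the o-fluoroaryllithium may eliminate LiF to an aryne or be quenched before carboxylation. The fallback sets out from 9 and comes back at 12 without any organolithium. It is a palladium-catalysed carbonylative lactonisation (Pd(OAc)2 5 mol%, 4,5-bis(diphenylphosphino)-9,9-dimethylxanthene, CO 1 atm, K2CO3, DMF, 100 °C), in which the acylpalladium intermediate is trapped by the neighbouring hydroxyl. New compounds on this path: none F0.

**Further compounds**
F0 | step 5 | none | none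
F1 | step 6 | (S)-2-bromo-1-fluoro-5-methoxy-3-[1-(methoxymethoxy)pentyl]benzene | CCCC[C@H](OCOC)c1cc(OC)cc(F)c1Br
F2 | step 6 | 2-fluoro-4-methoxy-6-[(1S)-1-(methoxymethoxy)pentyl]benzaldehyde | CCCC[C@H](OCOC)c1cc(OC)cc(F)c1C=O
F3 | step 6 | 2-(2,4-dimethoxy-6-pentylphenoxy)-4-methoxy-6-[(1S)-1-(methoxymethoxy)pentyl]benzaldehyde | CCCCCc1cc(OC)cc(OC)c1Oc1cc(OC)cc([C@@H](OCOC)CCCC)c1C=O
F4 | step 6 | 2-(2,4-dimethoxy-6-pentylphenoxy)-4-methoxy-6-[(1S)-1-(methoxymethoxy)pentyl]benzoic acid | CCCCCc1cc(OC)cc(OC)c1Oc1cc(OC)cc([C@@H](OCOC)CCCC)c1C(=O)O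
F5 | step 6 | 2-(2,4-dimethoxy-6-pentylphenoxy)-6-[(1S)-1-hydroxypentyl]-4-methoxybenzoic acid | CCCCCc1cc(OC)cc(OC)c1Oc1cc(OC)cc([C@@H](O)CCCC)c1C(=O)O
F6 | step 8 | sodium 2-(2,4-dihydroxy-6-pentylphenoxy)-4-hydroxy-6-[(1S)-1-hydroxypentyl]benzoate | CCCCCc1cc(O)cc(O)c1Oc1cc(O)cc([C@@H](O)CCCC)c1C(=O)[O-].[Na+]
F7 | step 8 | benzyl 2-(2,4-dihydroxy-6-pentylphenoxy)-4-hydroxy-6-[(1S)-1-hydroxypentyl]benzoate | CCCCCc1cc(O)cc(O)c1Oc1cc(O)cc([C@@H](O)CCCC)c1C(=O)OCc1ccccc1
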